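Read the plateaus first.

| setting | north | south-east | south-west | birch | oak |
|---|---|---|---|---|---|
| left-handed substrate | 5 mM | 20 mM | 10 mM | 10 mM | 10 mM |
| right-handed substrate | 5 mM | 20 mM | 10 mM | 10 mM | 10 mM |
| partner | 3 equiv | 3 equiv | 3 equiv | 3.00 equiv | 3.00 equiv |
| protic impurity | 10 mM | 10 mM | 20 mM | 10.0 mM | 10.0 mM |
| catalyst | 0.064 mol% (in portions, 3) | 0.064 mol% (in portions, 3) | 0.064 mol% (in portions, 3) | 0.064 mol% (in portions, 3) | 0.064 mol% (in portions, 3) |
| temperature | −25 °C | 10 °C | −25 °C |  |  |
| remark | run made earlier; portions every 15 min | run made earlier; portions every 15 min | run made earlier; portions every 15 min | at 40 °C throughout; the portions of catalyst follow each other after 15 min, the first at the start | at −20 °C until 5.0 h, from then on at 40 °C; the portions of catalyst follow each other after 15 min, the first at the start |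
| time |  |  |  | 10 h | 15 h |

| run | time / h | left-handed product / % | left-handed substrate / % |
|---|---|---|---|
| north | 1.33 | 6.3 | 42.6 |
| north | 3.00 | 9.5 | 42.3 |
| north | 6.00 | 7.2 | 43.4 |
| north | 15.0 | 6.3 | 43.0 |
| south-east | 0.333 | 5.4 | 44.7 |
| south-east | 0.667 | 6.8 | 43.9 |
| south-east | 1.33 | 6.0 | 44.6 |
| south-east | 3.00 | 6.2 | 43.3 |
| south-west | 4.00 | 15.5 | 34.5 |
| south-west | 8.00 | 15.1 | 36.1 |
| south-west | 12.0 | 17.8 | 32.7 |
| south-west | 15.0 | 15.5 | 32.9 |

(each reading ± 1 percentage point)

- catalyst is single-handed; left-handed substrate and right-handed substrate are mirror images of each other, charged as a racemate, each of them at the stated concentration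

- which one finishes higher in amount of left-handed product, in percent of the left-handed substrate and right-handed substrate together charged ("neither" within 2 percentage points) (birch / oak / neither)
- amount of left-handed product at the end, in percent of the left-handed substrate and right-handed substrate together charged, birch
- amount of left-handed product at the end, in percent of the left-handed substrate and right-handed substrate together charged, oak

Left-handed product in each earlier run shows no trend across its readings, while left-handed substrate stays in the flask, so each run stops early. Take the mean of each run: north 7.33%, south-west 16.0%, south-east 6.10%. At one loading, catalyst concentration goes with the charge of left-handed substrate, so divide by that charge. North gives 0.0147 /mM and south-west 0.0160 /mM. Their mean, 0.0153 /mM, is the cold yield per millimolar: the plateau fraction per millimolar of left-handed substrate at this loading. Both cold runs hold impurity at twice the left-handed substrate, whereas oak holds it level, so the reading carries that caveat.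

Now solve oak at both ends. If its stop is final before the warming, oak is simply a cold flask, at −20 °C rather than −25 °C, and gives 15.3%. If nothing stops it, left-handed product reaches 50%. The south-west run is already flat at 4.00 h, earlier than oak's change at 5.0 h, so I put oak at the first end, near 15.3%.

Birch is warm throughout. South-east gives 0.00305 /mM, which is 5.02 times lower than the cold value over 35.0 K, but south-east also holds impurity at half its left-handed substrate, so that factor carries both changes. Applying that factor once more, as a rough step over the 30.0 K up to 40 °C, I expect about 0.608% for birch, so I expect oak to finish higher.

The forecast also names oak but differs from my amounts, with 3% for birch and 10% for oak, saying of oak that “warming adds little”.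

Oak gives 15.7% and birch 0.166%, so oak finishes higher.

    partner + protic impurity → quenched reagent (k = 0.343 /M/s, Ea = 42.0 kJ/mol)
    partner + catalyst + left-handed substrate → catalyst + left-handed product (k = 29900 /M²/s, Ea = 9.00 kJ/mol)
    partner → decomposed reagent (k = 0.00287 /s, Ea = 66.0 kJ/mol)
    partner + catalyst + right-handed substrate → catalyst + right-handed product (k = 13500 /M²/s, Ea = 20.0 kJ/mol)
    (constants at −20 °C)

In oak at its first temperature, partner's half-life to decomposed reagent alone is 0.067 h, shorter than the 0.22 h for its reaction with right-handed substrate alone, reckoned as if the whole charge of catalyst and substrate were there at once. Partner, the limiting reagent, stands at 0% in oak at the change of temperature, 5.00 h. Oak's yield per millimolar comes to 0.0157 /mM, against the 0.0153 /mM read from the cold runs. Scaled in proportion to a flask like oak but with 0.038 mol% of catalyst, that reading gives 9.09%, and that flask stands at 10.8%.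

(The earlier runs and the new flask were generated by integration for an exercise.)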